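Cutting the C11–C15 bond, which joins the gem-dimethyl carbon to the β-carbon of the butenolide, opens the cyclohexane (C1, C14, C13, C12, C11, C15) and enlarges the 12-membered ring to a 14-membered cembranolide whose C1 carries the isopropenyl group of (R)-limonene. The route builds that macrocycle with C4 as a ketone and forms C11–C15 last: iron-hydride hydrogen-atom transfer to the isopropenyl group gives the tertiary C15 radical, which adds 6-endo to C11 of the polarised C11=C12 butenolide, closing the cyclohexane and contracting the macrocycle in one operation. C10 comes from (R)-epichlorohydrin, C6 from a reagent-controlled aldol ring closure.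

Key step: step 17

Assumption: the enol borinate made in step 15 with one enantiomer of Ipc2BCl attacks the si face of the enal, which gives 6S; that enantiomer is fixed in a first screen and the route is written for it.
Remark: locants are those of the target (C1 bridgehead CH, C4 bearing C20, C6 carbinol, C7=C8 with C19 on C8, C10 lactone CH–O, C11=C12, C15 gem-dimethyl carbon, C18 lactone C=O); the CIP label at C1 switches between R and S along the route only because neighbouring groups change priority, never by inversion.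
Remark: radicals and the metal salt of a product before aqueous work-up are not numbered.

Step 1
Reactants: 1 (R)-limonene
Product: 3 (R)-6-oxo-3-(prop-1-en-2-yl)heptanal, via limonene ozonide 2 (not isolated)
Conditions: O3 (1.0 equiv), CH2Cl2, −78 °C; PPh3, −78 °C → rt
Reagents that add atoms: ozone, [O-][O+]=O
Why: Criegee ozonolysis with one equivalent of ozone should cleave the electron-richer trisubstituted ring alkene before the 1,1-disubstituted isopropenyl group, and the stereocentre (future C1) is not touched.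

Step 2
Reactants: 3 (R)-6-oxo-3-(prop-1-en-2-yl)heptanal
Product: 4 (R)-7-hydroxy-5-(prop-1-en-2-yl)heptan-2-one
Conditions: NaBH4 (0.3 equiv), EtOH/CH2Cl2 (3:7), −78 °C
Reagents that add atoms: none
Why: Chemoselective borohydride reduction, since at −78 °C an aldehyde is reduced far faster than a methyl ketone.

Step 3
Reactants: 4 (R)-7-hydroxy-5-(prop-1-en-2-yl)heptan-2-one
Product: 5 (R)-5-(2-methyl-1,3-dioxolan-2-yl)-3-(prop-1-en-2-yl)pentan-1-ol
Conditions: HOCH2CH2OH, PPTS (cat.), PhH, reflux (Dean–Stark)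
Reagents that add atoms: ethylene glycol, OCCO
Why: Acid-catalysed ketalisation masks the C4 ketone against the enolate chemistry of step 11, and PPTS is too weak to isomerise the isopropenyl group.

Step 4
Reactants: 5 (R)-5-(2-methyl-1,3-dioxolan-2-yl)-3-(prop-1-en-2-yl)pentan-1-ol
Product: 6 2-[(R)-5-iodo-3-(prop-1-en-2-yl)pentyl]-2-methyl-1,3-dioxolane
Conditions: I2, PPh3, imidazole, CH2Cl2, 0 °C → rt
Reagents that add atoms: iodine, II
Why: Appel-type iodination of a primary alcohol by SN2 displacement of the alkoxyphosphonium group, under conditions that leave the ketal intact.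

Step 5
Reactants: 7 ethynyltrimethylsilane; 8 (R)-epichlorohydrin
Product: 10 (R)-1-chloro-5-(trimethylsilyl)pent-4-yn-2-ol, via lithium acetylide 9 (not isolated)
Conditions: n-BuLi, THF, −78 °C; BF3·OEt2; then 8, −78 °C
Reagents that add atoms: none
Why: Yamaguchi–Hirao BF3-assisted epoxide opening by the lithium acetylide at the unsubstituted epoxide carbon (SN2), so the C–O stereocentre of 8 (future C10) is carried over unchanged.

Step 6
Reactants: 10 (R)-1-chloro-5-(trimethylsilyl)pent-4-yn-2-ol
Product: 11 (R)-1-chloropent-4-yn-2-ol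
Conditions: AgNO3 (10 mol%), acetone/H2O, rt
Reagents that add atoms: none
Why: Silver-catalysed protodesilylation of the alkynylsilane under neutral conditions, which should not close the chlorohydrin to the epoxide.

Step 7
Reactants: 11 (R)-1-chloropent-4-yn-2-ol
Product: 13 (2E,5R)-6-chloro-3-methylhex-2-ene-1,5-diol, via alkenylalane 12 (not isolated)
Conditions: Me3Al (3 equiv), Cp2ZrCl2 (25 mol%), CH2Cl2, 0 °C → rt; evaporate; n-BuLi, THF, −78 °C; (CH2O)n, → rt
Reagents that add atoms: trimethylaluminium, C[Al](C)C; paraformaldehyde, C=O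
Why: Negishi zirconium-catalysed carboalumination adds methyl and aluminium syn across the terminal alkyne with methyl on the internal carbon, and hydroxymethylation of the alkenylalanate proceeds with retention, which fixes the 7E alkene and installs C19 and C6.

Step 8
Reactants: 13 (2E,5R)-6-chloro-3-methylhex-2-ene-1,5-diol
Product: 14 (2R,4E)-6-(tert-butyldimethylsilyloxy)-1-chloro-4-methylhex-4-en-2-ol
Conditions: TBSCl (1.05 equiv), imidazole, CH2Cl2, 0 °C
Reagents that add atoms: tert-butyldimethylsilyl chloride, CC(C)(C)[Si](C)(C)Cl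
Why: Silylation should take the unhindered primary allylic hydroxyl in preference to the secondary one.

Step 9
Reactants: 14 (2R,4E)-6-(tert-butyldimethylsilyloxy)-1-chloro-4-methylhex-4-en-2-ol
Product: 15 tert-butyldimethyl{[(E)-3-methyl-4-[(R)-oxiran-2-yl]but-2-en-1-yl]oxy}silane
Conditions: K2CO3, MeOH, rt
Reagents that add atoms: none
Why: Intramolecular Williamson etherification of the chlorohydrin, in which the C10–O bond is not broken, so the configuration is retained.

Step 10
Reactants: 15 tert-butyldimethyl{[(E)-3-methyl-4-[(R)-oxiran-2-yl]but-2-en-1-yl]oxy}silane; 16 (phenylthio)acetic acid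
Product: 19 (5R)-5-[(E)-4-(tert-butyldimethylsilyloxy)-2-methylbut-2-enyl]-3-(phenylthio)dihydrofuran-2(3H)-one (both C3 epimers), via dilithio phenylthioacetate 17 (not isolated), via hydroxy acid 18 (not isolated)
Conditions: 16, LDA (2 equiv per 16), THF, 0 °C; then 15, 0 °C → rt; dil. HCl to pH 4; PPTS (cat.), PhH, 50 °C
Reagents that add atoms: none
Why: The dianion of the α-thio acid opens the terminal epoxide at its CH2 carbon (SN2 alkylation) and the γ-hydroxy acid lactonises, a standard entry to α-phenylthio γ-lactones that leaves C10 untouched.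

Step 11
Reactants: 19 (5R)-5-[(E)-4-(tert-butyldimethylsilyloxy)-2-methylbut-2-enyl]-3-(phenylthio)dihydrofuran-2(3H)-one; 6 2-[(R)-5-iodo-3-(prop-1-en-2-yl)pentyl]-2-methyl-1,3-dioxolane
Product: 21 (5R)-5-[(E)-4-(tert-butyldimethylsilyloxy)-2-methylbut-2-enyl]-3-[(R)-5-(2-methyl-1,3-dioxolan-2-yl)-3-(prop-1-en-2-yl)pentyl]-3-(phenylthio)dihydrofuran-2(3H)-one (both C3 epimers), via lithium enolate 20 (not isolated)
Conditions: LiHMDS, THF/DMPU, −78 °C; then 6, −78 → 0 °C
Reagents that add atoms: none
Why: SN2 alkylation of the sulfur-stabilised lactone enolate by an unhindered primary iodide forms C12–C13, and the new C12 centre is destroyed in step 12.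

Step 12
Reactants: 21 (5R)-5-[(E)-4-(tert-butyldimethylsilyloxy)-2-methylbut-2-enyl]-3-[(R)-5-(2-methyl-1,3-dioxolan-2-yl)-3-(prop-1-en-2-yl)pentyl]-3-(phenylthio)dihydrofuran-2(3H)-one
Product: 23 (R)-5-[(E)-4-(tert-butyldimethylsilyloxy)-2-methylbut-2-enyl]-3-[(S)-5-(2-methyl-1,3-dioxolan-2-yl)-3-(prop-1-en-2-yl)pentyl]furan-2(5H)-one, via sulfoxide 22 (not isolated)
Conditions: mCPBA (1.0 equiv), CH2Cl2, −78 °C; then PhMe, CaCO3, 110 °C
Reagents that add atoms: none
Why: Sulfide oxidation, which is much faster than alkene epoxidation at −78 °C, followed by thermal sulfoxide syn-elimination, which in α-alkyl-α-sulfinyl γ-lactones takes a ring C11 hydrogen and gives the endocyclic C11=C12 butenolide.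

Step 13
Reactants: 23 (R)-5-[(E)-4-(tert-butyldimethylsilyloxy)-2-methylbut-2-enyl]-3-[(S)-5-(2-methyl-1,3-dioxolan-2-yl)-3-(prop-1-en-2-yl)pentyl]furan-2(5H)-one
Product: 24 (R)-5-[(E)-4-hydroxy-2-methylbut-2-enyl]-3-[(S)-6-oxo-3-(prop-1-en-2-yl)heptyl]furan-2(5H)-one
Conditions: 1 M HCl, THF, rt
Reagents that add atoms: water, O
Why: Acid hydrolysis removes the primary silyl ether and the dioxolane in one operation, and the butenolide, allylic alcohol and isopropenyl group should tolerate dilute acid at room temperature.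

Step 14
Reactants: 24 (R)-5-[(E)-4-hydroxy-2-methylbut-2-enyl]-3-[(S)-6-oxo-3-(prop-1-en-2-yl)heptyl]furan-2(5H)-one
Product: 25 (E)-3-methyl-4-{(R)-5-oxo-4-[(S)-6-oxo-3-(prop-1-en-2-yl)heptyl]-2,5-dihydrofuran-2-yl}but-2-enal
Conditions: MnO2, CH2Cl2, rt
Reagents that add atoms: none
Why: Manganese dioxide oxidises only the allylic alcohol, and the E geometry of the enal is kept.

Step 15
Reactants: 25 (E)-3-methyl-4-{(R)-5-oxo-4-[(S)-6-oxo-3-(prop-1-en-2-yl)heptyl]-2,5-dihydrofuran-2-yl}but-2-enal
Product: 27 (1S,6S,7E,10R)-6-hydroxy-4-oxo cembranolide (14-membered ring C1–C14; isopropenyl at C1; ketone at C4; C10–O–C18(=O)–C12=C11 butenolide), via C4 enol borinate 26 (not isolated)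
Conditions: Ipc2BCl (3 equiv, enantiomer giving the 6S configuration), Et3N, CH2Cl2, 0 °C, 25 added over 10 h (final 2 mM); −20 °C; then pH 7 buffer, MeOH, H2O2, 0 °C
Reagents that add atoms: none
Why: Intramolecular boron aldol reaction (Paterson aldol) in which the chloroborane/amine pair should enolise only the methyl ketone on its CH3 side, slow addition keeps the enol borinate dilute so that it adds to its own enal through a boron-bridged six-membered transition state, and the isopinocampheyl ligands direct attack to the si face of C6 to give 6S.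

Step 16
Reactants: 27 (1S,6S,7E,10R)-6-hydroxy-4-oxo cembranolide
Product: 28 (1S,6S,7E,10R)-6-(tert-butyldimethylsilyloxy)-4-oxo cembranolide
Conditions: TBSOTf, 2,6-lutidine, CH2Cl2, −78 °C
Reagents that add atoms: tert-butyldimethylsilyl triflate, CC(C)(C)[Si](C)(C)OS(=O)(=O)C(F)(F)F
Why: Silylation of the β-hydroxy ketone with a silyl triflate and a hindered pyridine at low temperature avoids retro-aldol cleavage and β-elimination.

Step 17
Reactants: 28 (1S,6S,7E,10R)-6-(tert-butyldimethylsilyloxy)-4-oxo cembranolide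
Product: 29 (1S,6S,7E,10R)-11,12-dihydro-4-oxo-6-(tert-butyldimethylsilyloxy)verticillanolide (C11 and C12 unassigned)
Conditions: Fe(acac)3 (30 mol%), PhSiH3 (2.5 equiv, slow addition), EtOH/(CH2OH)2 (5:1), 60 °C, 5 mM, degassed
Reagents that add atoms: none
Why: Fe(acac)3 and phenylsilane form an iron hydride that transfers a hydrogen atom to the terminal CH2 of the C1 isopropenyl group (Markovnikov), which creates the second C15 methyl and the tertiary C15 radical; this radical adds to C11 of the butenolide, and the C12 α-lactone radical is then reduced to the enolate and protonated by ethanol. The closest known reaction type is the metal-hydride hydrogen-atom-transfer reductive Giese coupling of 1,1-disubstituted alkenes with unsaturated esters and lactones, used here intramolecularly. The cyclohexane (C1, C14, C13, C12, C11, C15) closes 6-endo-trig, which at the same time turns the 14-membered ring into the 12-membered ring; 5-exo attack at C12 is disfavoured because C12 is fully substituted and is the electron-rich α-carbon of the polarised alkene. The new centres C11 and C12 are set by the ring (the radical can reach C11 only from the butenolide face on the side of the C1 tether; a cis ring fusion is expected after protonation) and need no control, since both become sp2 again in step 19. The step needs hydrogen-atom transfer at one alkene and addition at one carbon: the isopropenyl group is the only 1,1-disubstituted alkene because C4 is a ketone, the trisubstituted C7=C8 alkene next to the silyloxy group accepts a hydrogen atom much more slowly, and the nucleophilic tertiary radical is matched to the electrophilic β-carbon C11.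

Step 18
Reactants: 29 (1S,6S,7E,10R)-11,12-dihydro-4-oxo-6-(tert-butyldimethylsilyloxy)verticillanolide
Product: 30 (1S,6S,7E,10R)-6-(tert-butyldimethylsilyloxy)-11,12-dihydroverticilla-4(20),7-dien-18,10-olide
Conditions: Zn, CH2Br2, TiCl4 (Lombardo reagent), THF/CH2Cl2, 0 °C → rt
Reagents that add atoms: dibromomethane, BrCBr
Why: Takai–Lombardo methylenation, whose non-basic zinc/titanium methylene reagent converts ketones but not lactones and should neither eliminate the β-silyloxy group nor epimerise the lactone.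

Step 19
Reactants: 30 (1S,6S,7E,10R)-6-(tert-butyldimethylsilyloxy)-11,12-dihydroverticilla-4(20),7-dien-18,10-olide
Product: 34 (1R,6S,7E,10R)-6-(tert-butyldimethylsilyloxy)verticilla-4(20),7,11-trien-18,10-olide, via lithium enolate 31 (not isolated), via C12 selenide 32 (not isolated), via selenoxide 33 (not isolated)
Conditions: LDA, THF, −78 °C; PhSeBr, −78 °C; then H2O2, pyridine, 0 °C → rt
Reagents that add atoms: none
Why: Lactone enolate selenenylation followed by selenoxide syn-elimination, in which selenium should enter anti to the C15 gem-dimethyl carbon and hence cis to H-11, so that the nearly eclipsed ring-fusion C11–H is removed to give the tetrasubstituted C11=C12 butenolide and both centres made in step 17 are erased.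

Step 20
Reactants: 34 (1R,6S,7E,10R)-6-(tert-butyldimethylsilyloxy)verticilla-4(20),7,11-trien-18,10-olide
Product: 35 (1R,6S,7E,10R)-6-hydroxyverticilla-4(20),7,11-trien-18,10-olide
Conditions: HF·pyridine, pyridine, THF, 0 °C → rt
Reagents that add atoms: none
Why: Fluoride cleavage of the secondary silyl ether under buffered, non-basic conditions that should not epimerise C10 or ionise the allylic alcohol.

Step 21
Reactants: 35 (1R,6S,7E,10R)-6-hydroxyverticilla-4(20),7,11-trien-18,10-olide
Product: 36 CNP0289913.1, (1R,6S,7E,10R)-6-acetoxyverticilla-4(20),7,11-trien-18,10-olide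
Conditions: Ac2O, pyridine, DMAP (cat.), CH2Cl2, 0 °C → rt
Reagents that add atoms: acetic anhydride, CC(=O)OC(C)=O
Why: DMAP-catalysed acetylation of the secondary allylic alcohol, with retention at C6 because the C–O bond is not broken.

Compound list
1 | (R)-limonene | CC1=CC[C@@H](CC1)C(C)=C | starting material
2 | limonene ozonide (bicyclic 1,2,4-trioxolane across the ring alkene; acetal centres unassigned) | CC12CC[C@@H](C(C)=C)CC(OO1)O2 | intermediate
3 | (R)-6-oxo-3-(prop-1-en-2-yl)heptanal | O=CC[C@@H](CCC(C)=O)C(C)=C | intermediate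
4 | (R)-7-hydroxy-5-(prop-1-en-2-yl)heptan-2-one | OCC[C@@H](CCC(C)=O)C(C)=C | intermediate
5 | (R)-5-(2-methyl-1,3-dioxolan-2-yl)-3-(prop-1-en-2-yl)pentan-1-ol | OCC[C@@H](CCC1(C)OCCO1)C(C)=C | intermediate
6 | 2-[(R)-5-iodo-3-(prop-1-en-2-yl)pentyl]-2-methyl-1,3-dioxolane | ICC[C@@H](CCC1(C)OCCO1)C(C)=C | intermediate
7 | ethynyltrimethylsilane | C#C[Si](C)(C)C | starting material
8 | (R)-epichlorohydrin | ClC[C@H]1CO1 | starting material
9 | lithium (trimethylsilyl)acetylide | [Li]C#C[Si](C)(C)C | intermediate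
10 | (R)-1-chloro-5-(trimethylsilyl)pent-4-yn-2-ol | ClC[C@H](O)CC#C[Si](C)(C)C | intermediate
11 | (R)-1-chloropent-4-yn-2-ol | ClC[C@H](O)CC#C | intermediate
12 | (E)-alkenyldimethylalane, dimethylaluminium alkoxide of (2R,4E)-1-chloro-5-(dimethylalumanyl)-4-methylpent-4-en-2-ol | C[Al](C)/C=C(\C)C[C@@H](O[Al](C)C)CCl | intermediate
13 | (2E,5R)-6-chloro-3-methylhex-2-ene-1,5-diol | OC/C=C(\C)C[C@@H](O)CCl | intermediate
14 | (2R,4E)-6-(tert-butyldimethylsilyloxy)-1-chloro-4-methylhex-4-en-2-ol | CC(C)(C)[Si](C)(C)OC/C=C(\C)C[C@@H](O)CCl | intermediate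
15 | tert-butyldimethyl{[(E)-3-methyl-4-[(R)-oxiran-2-yl]but-2-en-1-yl]oxy}silane | CC(C)(C)[Si](C)(C)OC/C=C(\C)C[C@@H]1CO1 | intermediate
16 | (phenylthio)acetic acid | OC(=O)CSc1ccccc1 | starting material
17 | dilithio phenylthioacetate (lithium 2-lithio-2-(phenylthio)acetate) | [Li]OC(=O)C([Li])Sc1ccccc1 | intermediate
18 | (4R,6E)-8-(tert-butyldimethylsilyloxy)-4-hydroxy-6-methyl-2-(phenylthio)oct-6-enoic acid (C2 epimers) | OC(=O)C(Sc1ccccc1)C[C@H](O)C/C(C)=C/CO[Si](C)(C)C(C)(C)C | intermediate
19 | (5R)-5-[(E)-4-(tert-butyldimethylsilyloxy)-2-methylbut-2-enyl]-3-(phenylthio)dihydrofuran-2(3H)-one (C3 epimers) | O=C1O[C@H](C/C(C)=C/CO[Si](C)(C)C(C)(C)C)CC1Sc2ccccc2 | intermediate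
20 | lithium enolate of 19 | [Li]OC1=C(Sc2ccccc2)C[C@@H](C/C(C)=C/CO[Si](C)(C)C(C)(C)C)O1 | intermediate
21 | (5R)-5-[(E)-4-(tert-butyldimethylsilyloxy)-2-methylbut-2-enyl]-3-[(R)-5-(2-methyl-1,3-dioxolan-2-yl)-3-(prop-1-en-2-yl)pentyl]-3-(phenylthio)dihydrofuran-2(3H)-one (C3 epimers) | O=C1O[C@H](C/C(C)=C/CO[Si](C)(C)C(C)(C)C)CC1(Sc2ccccc2)CC[C@@H](CCC3(C)OCCO3)C(C)=C | intermediate
22 | S-oxide (sulfoxide) of 21 | O=C1O[C@H](C/C(C)=C/CO[Si](C)(C)C(C)(C)C)CC1(S(=O)c2ccccc2)CC[C@@H](CCC3(C)OCCO3)C(C)=C | intermediate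
23 | (R)-5-[(E)-4-(tert-butyldimethylsilyloxy)-2-methylbut-2-enyl]-3-[(S)-5-(2-methyl-1,3-dioxolan-2-yl)-3-(prop-1-en-2-yl)pentyl]furan-2(5H)-one | O=C1O[C@H](C/C(C)=C/CO[Si](C)(C)C(C)(C)C)C=C1CC[C@@H](CCC2(C)OCCO2)C(C)=C | intermediate
24 | (R)-5-[(E)-4-hydroxy-2-methylbut-2-enyl]-3-[(S)-6-oxo-3-(prop-1-en-2-yl)heptyl]furan-2(5H)-one | O=C1O[C@H](C/C(C)=C/CO)C=C1CC[C@@H](CCC(C)=O)C(C)=C | intermediate
25 | (E)-3-methyl-4-{(R)-5-oxo-4-[(S)-6-oxo-3-(prop-1-en-2-yl)heptyl]-2,5-dihydrofuran-2-yl}but-2-enal | O=C1O[C@H](C/C(C)=C/C=O)C=C1CC[C@@H](CCC(C)=O)C(C)=C | intermediate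
26 | C4 enol diisopinocampheylborinate of 25 (boron on the C4 enol oxygen, C4=C5H2; hand of the Ipc groups not drawn) | C=C(OB(C2CC3CC(C2C)C3(C)C)C2CC3CC(C2C)C3(C)C)CC[C@@H](C(C)=C)CCC1=C[C@@H](C/C(C)=C/C=O)OC1=O | intermediate
27 | (1S,6S,7E,10R)-6-hydroxy-4-oxo cembranolide (14-membered ring, C1 isopropenyl, C4 ketone, C18,10-butenolide with C11=C12) | O=C1CC[C@@H](C(C)=C)CCC3=C[C@@H](C/C(C)=C/[C@@H](O)C1)OC3=O | intermediate
28 | (1S,6S,7E,10R)-6-(tert-butyldimethylsilyloxy)-4-oxo cembranolide (precursor of the key step) | O=C1CC[C@@H](C(C)=C)CCC3=C[C@@H](C/C(C)=C/[C@@H](O[Si](C)(C)C(C)(C)C)C1)OC3=O | intermediate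
29 | (1S,6S,7E,10R)-11,12-dihydro-4-oxo-6-(tert-butyldimethylsilyloxy)verticillanolide (C11, C12 unassigned) | O=C1CC[C@@H]2CCC3C([C@@H](C/C(C)=C/[C@@H](O[Si](C)(C)C(C)(C)C)C1)OC3=O)C2(C)C | intermediate
30 | (1S,6S,7E,10R)-6-(tert-butyldimethylsilyloxy)-11,12-dihydroverticilla-4(20),7-dien-18,10-olide (C11, C12 unassigned) | C=C1CC[C@@H]2CCC3C([C@@H](C/C(C)=C/[C@@H](O[Si](C)(C)C(C)(C)C)C1)OC3=O)C2(C)C | intermediate
31 | lithium enolate of 30 (C12=C18–OLi; C11 unassigned) | C=C1CC[C@@H]2CCC3=C(O[Li])O[C@H](C/C(C)=C/[C@@H](O[Si](C)(C)C(C)(C)C)C1)C3C2(C)C | intermediate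
32 | 12-(phenylselanyl) derivative of 30 (selenium expected cis to H-11; C11, C12 unassigned) | C=C1CC[C@@H]2CCC3([Se]c4ccccc4)C([C@@H](C/C(C)=C/[C@@H](O[Si](C)(C)C(C)(C)C)C1)OC3=O)C2(C)C | intermediate
33 | selenoxide of 32 | C=C1CC[C@@H]2CCC3([Se](=O)c4ccccc4)C([C@@H](C/C(C)=C/[C@@H](O[Si](C)(C)C(C)(C)C)C1)OC3=O)C2(C)C | intermediate
34 | (1R,6S,7E,10R)-6-(tert-butyldimethylsilyloxy)verticilla-4(20),7,11-trien-18,10-olide | C=C1CC[C@@H]2CCC3=C([C@@H](C/C(C)=C/[C@@H](O[Si](C)(C)C(C)(C)C)C1)OC3=O)C2(C)C | intermediate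
35 | (1R,6S,7E,10R)-6-hydroxyverticilla-4(20),7,11-trien-18,10-olide | C=C1CC[C@@H]2CCC3=C([C@@H](C/C(C)=C/[C@@H](O)C1)OC3=O)C2(C)C | intermediate
36 | CNP0289913.1, (1R,6S,7E,10R)-6-acetoxyverticilla-4(20),7,11-trien-18,10-olide | C=C1CC[C@@H]2CCC3=C([C@@H](C/C(C)=C/[C@@H](OC(C)=O)C1)OC3=O)C2(C)C | target

Total step count: 21. Longest linear sequence: 17 steps (steps 5–21, from ethynyltrimethylsilane and (R)-epichlorohydrin); the limonene branch (steps 1–4) joins at step 11.

Steps most likely to fail

1. Step 17 (key step). What may go wrong: the iron hydride reduces the C15 radical before it cyclises (net hydrogenation of the isopropenyl group), or hydrogen-atom transfer also reaches C7=C8. The fallback makes the same radical and the same C11–C15 bond by known chemistry, with no metal hydride present in the ring-closing step; it sets out from 28 and comes back at 29. Mukaiyama hydration of 28 (Co(acac)2 cat., PhSiH3, O2, THF/i-PrOH; oxygen traps the radical before it can cyclise) should give the C15 tertiary alcohol F1. Methyl chlorooxoacetate, Et3N and DMAP should give the methyl oxalate F2, and one equivalent of CsOH the caesium oxalate F3. Blue-light irradiation with Ir[dF(CF3)ppy]2(dtbbpy)PF6 in DME/DMF/H2O should expel two CO2, and the tertiary radical should add to C11 in a photoredox Giese cyclisation to give 29.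

2. Step 15. What may go wrong: oligomerisation in place of ring closure, poor facial selectivity at C6 inside the macrocyclic transition state, or enolisation of the butenolide with loss of configuration at C10. The fallback fixes C6 in an intermolecular aldol reaction and closes the ring at C12–C13 instead; it sets out from 4 and 19 and comes back at 28. Appel iodination of 4 should give the iodo ketone F4. HF·pyridine on 19 should give the allylic alcohol F5, and MnO2 the enal F6. The (+)-Ipc2B enolate of F4 should add to F6 to give the (6S)-β-hydroxy ketone F7, and TBSOTf/2,6-lutidine the silyl ether F8. Noyori ketalisation [(TMSOCH2)2, TMSOTf cat., −78 °C] should give the dioxolane F9. KHMDS in THF at high dilution should close the 14-membered ring by intramolecular alkylation of the α-phenylthio lactone enolate with the primary iodide, a known macrocyclisation type, to give the macrocyclic sulfide F10. mCPBA and then heat should give the butenolide ketal F11, and PPTS in wet acetone should free the C4 ketone to give 28.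

3. Step 19. What may go wrong: the selenium electrophile adds to the C4(20) or C7 alkene, or the syn-elimination removes H-13 in place of H-11. The fallback is a Saegusa–Ito dehydrogenation, which uses no electrophilic selenium and goes through a palladium enolate; it sets out from 30 and comes back at 34. LDA and then TBSCl/DMPU should give the silyl ketene acetal F12, and Pd(OAc)2 in MeCN should give 34 by β-hydride elimination, in which reversible hydride re-addition can favour the tetrasubstituted butenolide.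

Further compounds
F1 | step 17 | (1S,6S,7E,10R)-6-(tert-butyldimethylsilyloxy)-1-(2-hydroxypropan-2-yl)-4-oxo cembranolide (C15 tertiary alcohol) | O=C1CC[C@@H](C(C)(C)O)CCC3=C[C@@H](C/C(C)=C/[C@@H](O[Si](C)(C)C(C)(C)C)C1)OC3=O
F2 | step 17 | C15 methyl oxalate of F1 | O=C1CC[C@@H](C(C)(C)OC(=O)C(=O)OC)CCC3=C[C@@H](C/C(C)=C/[C@@H](O[Si](C)(C)C(C)(C)C)C1)OC3=O
F3 | step 17 | caesium C15 oxalate of F1 | O=C1CC[C@@H](C(C)(C)OC(=O)C(=O)[O-])CCC3=C[C@@H](C/C(C)=C/[C@@H](O[Si](C)(C)C(C)(C)C)C1)OC3=O.[Cs+]
F4 | step 15 | (R)-7-iodo-5-(prop-1-en-2-yl)heptan-2-one | ICC[C@@H](CCC(C)=O)C(C)=C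
F5 | step 15 | (5R)-5-[(E)-4-hydroxy-2-methylbut-2-enyl]-3-(phenylthio)dihydrofuran-2(3H)-one (C3 epimers) | O=C1O[C@H](C/C(C)=C/CO)CC1Sc2ccccc2
F6 | step 15 | (E)-3-methyl-4-[(2R)-5-oxo-4-(phenylthio)tetrahydrofuran-2-yl]but-2-enal (C4 epimers) | O=C1O[C@H](C/C(C)=C/C=O)CC1Sc2ccccc2
F7 | step 15 | (6S)-β-hydroxy ketone from F4 and F6 (open chain: C13 iodide, C4 ketone, C6 OH, α-phenylthio lactone) | ICC[C@@H](CCC(=O)C[C@H](O)/C=C(C)/C[C@@H]1CC(Sc2ccccc2)C(=O)O1)C(C)=C
F8 | step 15 | 6-O-tert-butyldimethylsilyl ether of F7 | ICC[C@@H](CCC(=O)C[C@H](O[Si](C)(C)C(C)(C)C)/C=C(C)/C[C@@H]1CC(Sc2ccccc2)C(=O)O1)C(C)=C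
F9 | step 15 | C4 ethylene ketal (dioxolane) of F8 | ICC[C@@H](CCC2(OCCO2)C[C@H](O[Si](C)(C)C(C)(C)C)/C=C(C)/C[C@@H]1CC(Sc3ccccc3)C(=O)O1)C(C)=C
F10 | step 15 | macrocyclic 12-(phenylthio)-11,12-dihydro C4-ketal of 28 (C12 epimers) | C1C[C@H](C(C)=C)CCC2(OCCO2)C[C@H](O[Si](C)(C)C(C)(C)C)/C=C(C)/C[C@@H]3CC1(Sc4ccccc4)C(=O)O3
F11 | step 15 | C4 ethylene ketal of 28 | C1C[C@H](C(C)=C)CCC2(OCCO2)C[C@H](O[Si](C)(C)C(C)(C)C)/C=C(C)/C[C@@H]3C=C1C(=O)O3
F12 | step 19 | tert-butyldimethylsilyl ketene acetal of 30 (C12=C18–OSi) | C=C1CC[C@@H]2CCC3=C(O[Si](C)(C)C(C)(C)C)O[C@H](C/C(C)=C/[C@@H](O[Si](C)(C)C(C)(C)C)C1)C3C2(C)C
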